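## The problem

Numbering follows the germacrane skeleton: ring carbons C1–C10, methyl C14 on C10, methyl C15 on C4, lactone carbons C11 and C12, exocyclic methylene C13. The target is a ten-membered carbocycle trans-fused through C6 and C7 to an α-methylene-γ-butyrolactone (oxygen on C6). It carries a Z-trisubstituted C4=C5 alkene, a C1–C10 oxirane in which C2 and C9 are cis, and a C8 ester of (2S,3R)-2,3-dimethyloxirane-2-carboxylic acid. Five ring stereocentres (1S,6R,7R,8R,10R) must be set. C6 can direct C7 across the lactone, and a C10 carbinol can direct C8 through their 1,3-relationship (O8 and O10 are anti in the target). C1 and C10 have no neighbour to lean on and must come out of the ring-forming event. The ten-membered closure has to be strongly driven and must leave the Z alkene alone. The methylene lactone, both oxiranes, the allylic C6–O bond and any C8 ketone (β to the lactone oxygen, so open to E1cB ring opening) will not survive strong base, strong acid or low-valent metals, so the methylene group and the oxiranes are best carried masked until late. The feature that permits a convergent assembly is that C7 is the β-carbon and C11 the α-carbon of the lactone: a C7=C11 butenolide can accept a C8 acyl-anion equivalent at C7, and the resulting enolate can accept C13 as a one-carbon electrophile.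

## Retrosynthesis

**C13–N (30 from 28).** The conjugated methylene is released last, from the dimethylaminomethyl lactone 28 by N-methylation (29) and loss of trimethylamine. The amine keeps C11=C13 out of every reductive and basic step before it, and the forward reaction asks only for mild base.

**C1–O of the oxirane (28 from 27).** The oxirane is traced to hydroxy mesylate 27 (C10 carbinol, C1 sulfonate). Closure inverts C1, so the cis-oxirane requires a trans-1,10-diol of configuration 1R,10R. Epoxidising a C1=C10 alkene would instead have to discriminate against C4=C5 and choose a face; the displacement is stereospecific and touches neither alkene.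

**C8–O acyl bond (27 from 22 and 25).** Acylation is placed before the base-mediated closure so that a free C8 alkoxide can neither attack C1 (five-membered ether) nor translactonise onto C12. Acid 25 comes from (E)-2-methylbut-2-en-1-ol 23 by asymmetric epoxidation (24) and oxidation.

**C8–H (22 from 21, then 20 and 19).** In ketone 21 the C10 hydroxyl is β to the carbonyl, and O8/O10 are anti in the target, so hydride delivered from that hydroxyl gives 8R. For this reason C8 stays masked as the dithiane until C10 exists; reducing an open-chain C8 ketone next to C7 alone would have no reliable bias. The mesylate is installed on diol 19 while C1–OH is the only secondary hydroxyl (20), which removes any later need to tell C1–OH from C8–OH.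

**C1–C10 (19 from 18).** A reductive carbonyl coupling of keto aldehyde 18 creates the ring and both oxygens of the future oxirane in one bond. The two carbonyls travel as simple acetals, whereas closure at a neighbouring bond would need C1 and C10 built beforehand. The forward reaction must close a ten-membered ring at high dilution, give the trans-diol and select the 10R face.

**C7–C8 and C11–C13 (18 from 17; 17 from 13, 9 and 14).** Aqueous acid takes 17 to 18 because O,O-acetals hydrolyse while the S,S-acetal does not. Lactone 17 is then cut at the two bonds that flank the lactone α- and β-carbons, giving lithiated dithiane 13 (C8, with C9 and ketal C10), butenolide 9 (C6 stereocentre, Z-alkenyl chain ending in the C1 acetal) and iminium salt 14 (C13). Three pieces of comparable size are joined in one flask with no ring closed, and C6 controls C7.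

**Butenolide 9.** It comes from ynoate 7 by semihydrogenation and lactonisation (via 8). Carbinol 7 is cut at C6–C7 to Z-enal 5 and methyl propiolate 6, and the single stereocentre comes from a catalytic asymmetric alkynylation. Enal 5 is reached from neryl acetate 1 through 2, 3 and 4, so the Z alkene is bought rather than made.

**Dithiane 13.** Alkylating 1,3-dithiane with a bromomethyl dioxolane would be an SN2 reaction at a neopentyl-type carbon. The dithiane is therefore made by double thiol addition of propane-1,3-dithiol 11 to but-3-yn-2-one 10 (12), followed by ketalisation.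

## Roads not taken

**Alternative 1:** The cut is C6–C7 of the carbocycle, made through a thirteen-membered diallylic ether A1 in which oxygen links C6 and C13. Deprotonation at C6 and a [2,3]-Wittig shift across C7=C11 would contract the ether to the ten-membered dienol A2.
- Merits: the C–C bond forms in an ordered intramolecular rearrangement, not a high-dilution bimolecular-type closure. C6 and C7 are set together. C11=C13 is already present in A2, which is better than the aminomethyl detour of the chosen plan.
- Weak points: A1 needs its own macrocyclic etherification. C6 and C13 are both allylic α-oxy positions, and a [1,2]-shift competes. The C6/C7 outcome relative to C8 depends on a macrocyclic transition state. After A2, C12 must still be raised to the lactone level.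
- The largest gap is the oxirane: the C1=C10 alkene must be epoxidised on one face in the presence of two other alkenes, and the C6 hydroxyl would steer a metal-directed epoxidation toward C4=C5.
- Comparison: the chosen plan sets convergence against this road's direct methylene group, and derives the oxirane stereospecifically from a diol.

**Alternative 2:** The cut is C3–C4. Hydroboration of the vinyl group on the oxirane carbon of A3 and palladium-catalysed coupling of the C3–boron bond with the C4 alkenyl iodide would close the ring to A4.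
- Merits: the Z geometry is carried over from the iodide with retention. All five ring stereocentres and the oxirane exist before closure, so the ring closure creates no stereocentre. This is clearly better than the pinacol of the chosen plan, whose facial selectivity is uncertain.
- Weak points: ten-membered rings are at the unfavourable end for sp3–sp2 macrocyclic couplings. A vinyl oxirane is opened by zerovalent palladium if any of it escapes hydroboration. The basic aqueous coupling medium meets a lactone. A3 needs a long linear sequence with the oxirane carried throughout. A4 still lacks C13, so α-methylenation, desilylation and acylation follow.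
- Comparison: the chosen plan is much shorter to its cyclisation substrate and brings C13 in during the key step.

**Alternative 3:** The cut is C9–C10. Reductive enolate formation at the bromomethyl ketone of A5 with SmI2 and aldol-type addition to the C10 methyl ketone, chelated through the C1 ether oxygen, would give A6.
- Merits: samarium-mediated closures of medium rings are well documented. Chelation should fix C10 relative to a pre-set C1, which is more predictable than the pinacol here. A6 contains the same β-hydroxy ketone that the chosen plan reduces to set C8.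
- Weak points: the enolate precursor sits at C8, whose β-carbon C6 carries the lactone oxygen, so reductive β-elimination of the carboxylate threatens the lactone. A5 must carry C1, C6 and C7 through a longer linear sequence. The PMB ether must be removed and C1 activated with inversion. C13 is again missing.
- Comparison: the chosen plan shares the late C8/C10 logic, reaches the ring-closure substrate in far fewer operations, and concedes this road's better control of C10.

Key step: step 9

Assumption: the (S,S) enantiomer of the ProPhenol ligand is taken to be the one that gives the 4R carbinol 7; if its sense is the opposite, the (R,R) ligand is used in the same way.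

Remark: names of ring compounds use the germacrane numbering defined above; the C7 descriptor changes between S and R with the C8 substituent by priority only, while C1 is truly inverted in step 18.

## Steps

Step 1
Reactants: 1 neryl acetate [(2Z)-3,7-dimethylocta-2,6-dien-1-yl acetate]
Product: 2 (2Z)-3-methyl-6-oxohex-2-en-1-yl acetate
Conditions: O3 (1 equiv), CH2Cl2/MeOH, −78 °C; then Me2S, −78 °C to rt
Reagents that add atoms: ozone, [O-][O+]=O
Why: Selective ozonolysis with reductive work-up; the remote trisubstituted alkene is more electron-rich than the one flanked by the allylic acetate, so one equivalent of ozone should cleave it alone and leave the Z alkene untouched.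

Step 2
Reactants: 2 (2Z)-3-methyl-6-oxohex-2-en-1-yl acetate
Product: 3 (2Z)-6,6-dimethoxy-3-methylhex-2-en-1-yl acetate
Conditions: HC(OMe)3, MeOH, PPTS (cat.), rt
Reagents that add atoms: trimethyl orthoformate, COC(OC)OC
Why: Acid-catalysed acetalisation driven by the orthoester; the aldehyde (future C1) is masked in a form stable to base, organometallics and hydrogenation.

Step 3
Reactants: 3 (2Z)-6,6-dimethoxy-3-methylhex-2-en-1-yl acetate
Product: 4 (2Z)-6,6-dimethoxy-3-methylhex-2-en-1-ol
Conditions: K2CO3 (cat.), MeOH, rt
Reagents that add atoms: none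
Why: Base-catalysed transesterification of the acetate; the dimethyl acetal and the alkene geometry are inert to methoxide.

Step 4
Reactants: 4 (2Z)-6,6-dimethoxy-3-methylhex-2-en-1-ol
Product: 5 (2Z)-6,6-dimethoxy-3-methylhex-2-enal
Conditions: TEMPO (cat.), PhI(OAc)2, CH2Cl2, rt
Reagents that add atoms: none
Why: Oxoammonium-mediated oxidation of an allylic alcohol under nearly neutral conditions, chosen because it is known to preserve Z-enals; 5 is used at once.

Step 5
Reactants: 5 (2Z)-6,6-dimethoxy-3-methylhex-2-enal; 6 methyl propiolate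
Product: 7 methyl (4R,5Z)-4-hydroxy-9,9-dimethoxy-6-methylnon-5-en-2-ynoate
Conditions: (S,S)-ProPhenol (cat.), Me2Zn, Ph3P=O (cat.), toluene, 4 °C; aq. NH4Cl
Reagents that add atoms: none
Why: Zinc–ProPhenol catalysed asymmetric alkynylation of an enal with a propiolate; the dinuclear chiral zinc alkynyl complex delivers the alkyne to one aldehyde face, setting C6 by reagent control.

Step 6
Reactants: 7 methyl (4R,5Z)-4-hydroxy-9,9-dimethoxy-6-methylnon-5-en-2-ynoate
Product: 9 (5S)-5-[(1Z)-5,5-dimethoxy-2-methylpent-1-en-1-yl]furan-2(5H)-one, via Z-hydroxy enoate 8 (not isolated)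
Conditions: H2 (1 atm), Pd/CaCO3 poisoned with Pb(OAc)2 (Lindlar catalyst), quinoline, EtOAc, rt; then PPTS (cat.), CH2Cl2, rt
Reagents that add atoms: none
Why: Syn semihydrogenation gives the Z-enoate, whose γ-hydroxyl is placed to lactonise with loss of methanol; the carbinol centre is not touched (its descriptor becomes S only through the priority change).

Step 7
Reactants: 10 but-3-yn-2-one; 11 propane-1,3-dithiol
Product: 12 1-(1,3-dithian-2-yl)propan-2-one
Conditions: NaOMe (cat.), MeOH/CH2Cl2, −10 °C to rt
Reagents that add atoms: none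
Why: Double conjugate (thia-Michael) addition of a 1,3-dithiol to an ynone, a standard entry to β-keto dithianes that avoids an SN2 reaction at a neopentyl-type carbon.

Step 8
Reactants: 12 1-(1,3-dithian-2-yl)propan-2-one
Product: 13 2-[(2-methyl-1,3-dioxolan-2-yl)methyl]-1,3-dithiane
Conditions: HOCH2CH2OH, TsOH (cat.), benzene, reflux, Dean–Stark trap
Reagents that add atoms: ethylene glycol, OCCO
Why: Acid-catalysed ketalisation with azeotropic removal of water; the ketone (future C10) must be masked before the dithiane C–H is lithiated.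

Step 9
Reactants: 13 2-[(2-methyl-1,3-dioxolan-2-yl)methyl]-1,3-dithiane; 9 (5S)-5-[(1Z)-5,5-dimethoxy-2-methylpent-1-en-1-yl]furan-2(5H)-one; 14 dimethylmethyleneiminium iodide (Eschenmoser's salt)
Product: 17 (3R,4S,5R)-3-[(dimethylamino)methyl]-5-[(1Z)-5,5-dimethoxy-2-methylpent-1-en-1-yl]-4-{2-[(2-methyl-1,3-dioxolan-2-yl)methyl]-1,3-dithian-2-yl}oxolan-2-one, via lithiated dithiane 15 (not isolated), via lithium lactone enolate 16 (not isolated)
Conditions: 13 (slight excess), n-BuLi, THF, −30 °C; DMPU, −78 °C; 9 in THF added slowly, −78 °C; then solid CH2=NMe2 I (14), −78 to 0 °C; aq. NaHCO3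
Reagents that add atoms: none
Why: Deprotonation of 13 at the dithiane carbon gives the tertiary carbanion 15 (C8), which in THF–DMPU is a solvent-separated, soft nucleophile and adds to C7 of butenolide 9 in the 1,4-sense to give enolate 16. The closest known reaction type is the tandem conjugate addition of 2-lithio-1,3-dithianes to γ-substituted butenolides with in situ C-alkylation of the lactone enolate, combined with the aminomethylation of lactone enolates by dimethylmethyleneiminium salts. No ring is closed; the two skeletal bonds C7–C8 and C11–C13 are formed. The C7 stereocentre is controlled by C6, because the nucleophile enters the flat butenolide on the face opposite the Z-alkenyl group and so gives the trans-4,5 relationship. The C11 stereocentre is controlled by C7, because the iminium ion attacks 16 anti to the bulky dithianyl group; this centre is erased in step 19. The step needs 1,4- over 1,2-addition, which the polar cosolvent, the hindered sulfur-stabilised anion and the low electrophilicity of a lactone carbonyl should secure. It also needs addition to outrun proton transfer from the allylic C6–H, for which the high rate of conjugate addition at −78 °C is relied on, and C- over O-attack on the enolate, which the soft iminium carbon favours. Using slightly less n-BuLi than 13 ensures that no alkyllithium is left to attack the lactone.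

Step 10
Reactants: 17 (3R,4S,5R)-3-[(dimethylamino)methyl]-5-[(1Z)-5,5-dimethoxy-2-methylpent-1-en-1-yl]-4-{2-[(2-methyl-1,3-dioxolan-2-yl)methyl]-1,3-dithian-2-yl}oxolan-2-one
Product: 18 (3R,4S,5R)-3-[(dimethylamino)methyl]-5-[(1Z)-2-methyl-5-oxopent-1-en-1-yl]-4-[2-(2-oxopropyl)-1,3-dithian-2-yl]oxolan-2-one
Conditions: 1 M HCl, THF, rt; then aq. NaHCO3
Reagents that add atoms: water, O
Why: Acid hydrolysis of the dimethyl acetal and the dioxolane; the S,S-acetal is inert to aqueous acid, so C1 and C10 are unmasked while C8 stays protected, and the protonated amine and the lactone are stable at room temperature.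

Step 11
Reactants: 18 (3R,4S,5R)-3-[(dimethylamino)methyl]-5-[(1Z)-2-methyl-5-oxopent-1-en-1-yl]-4-[2-(2-oxopropyl)-1,3-dithian-2-yl]oxolan-2-one
Product: 19 (1R,4Z,6R,7S,10R,11R)-13-(dimethylamino)-1,10-dihydroxy-8,8-(propane-1,3-diyldisulfanediyl)germacr-4-en-12,6-olide
Conditions: TiCl3(DME)1.5, Zn–Cu, DME, reflux (reagent formation); then 18 by syringe pump at high dilution, 25 °C; aq. K2CO3
Reagents that add atoms: none
Why: Titanium-induced intramolecular pinacol coupling (McMurry type): low-valent titanium reduces both carbonyls to ketyls that couple on the metal, and slow addition favours ring closure over oligomers. Closures of ten-membered and larger rings by this reagent are known to lean toward the trans-diol, the relationship needed here; which face of the C10 ketone bonds (10R is needed) is decided by the conformation imposed by the trans-lactone, the Z alkene and the C8 dithiane, and is the least secure point of the route. Sulfides and amines are tolerated by the reagent at 25 °C, and the lactone is harder to reduce than either carbonyl.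

Step 12
Reactants: 19 (1R,4Z,6R,7S,10R,11R)-13-(dimethylamino)-1,10-dihydroxy-8,8-(propane-1,3-diyldisulfanediyl)germacr-4-en-12,6-olide
Product: 20 (1R,4Z,6R,7S,10R,11R)-13-(dimethylamino)-10-hydroxy-1-(methanesulfonyloxy)-8,8-(propane-1,3-diyldisulfanediyl)germacr-4-en-12,6-olide
Conditions: MsCl, Et3N, CH2Cl2, −20 °C
Reagents that add atoms: methanesulfonyl chloride, CS(=O)(=O)Cl
Why: Sulfonylation of the only secondary hydroxyl; the tertiary C10 hydroxyl does not react, and at −20 °C with an amine base the hydroxy mesylate should not yet close to the oxirane.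

Step 13
Reactants: 20 (1R,4Z,6R,7S,10R,11R)-13-(dimethylamino)-10-hydroxy-1-(methanesulfonyloxy)-8,8-(propane-1,3-diyldisulfanediyl)germacr-4-en-12,6-olide
Product: 21 (1R,4Z,6R,7S,10R,11R)-13-(dimethylamino)-10-hydroxy-1-(methanesulfonyloxy)-8-oxogermacr-4-en-12,6-olide
Conditions: PhI(OCOCF3)2, CF3CO2H (1 equiv), MeCN/H2O, 0 °C; NaH2PO4/Na2HPO4 buffer (pH 6) work-up; crude ammonium salt used directly
Reagents that add atoms: water, O
Why: Oxidative dethioacetalisation with a hypervalent iodine reagent; the amine is protected as its trifluoroacetate salt, and the ketone is kept on the acidic side throughout because base would open the lactone by E1cB loss of the C6 carboxylate or epimerise C7.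

Step 14
Reactants: 21 (1R,4Z,6R,7S,10R,11R)-13-(dimethylamino)-10-hydroxy-1-(methanesulfonyloxy)-8-oxogermacr-4-en-12,6-olide
Product: 22 (1R,4Z,6R,7R,8R,10R,11R)-13-(dimethylamino)-8,10-dihydroxy-1-(methanesulfonyloxy)germacr-4-en-12,6-olide
Conditions: Me4NBH(OAc)3, AcOH/MeCN, −30 °C
Reagents that add atoms: none
Why: Hydroxyl-directed anti reduction of a β-hydroxy ketone (Evans–Saksena): the C10 hydroxyl exchanges onto boron and delivers hydride through a six-membered transition state to the carbonyl face on its own side, so the new C8 hydroxyl ends anti to O10, which is 8R. The reagent is too weak to reduce the ketone or the lactone without this delivery, and the acidic medium protects the β-acyloxy ketone and the mesylate.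

Step 15
Reactants: 23 (2E)-2-methylbut-2-en-1-ol
Product: 24 [(2R,3R)-2,3-dimethyloxiran-2-yl]methanol
Conditions: Ti(OiPr)4 (cat.), D-(−)-diethyl tartrate (cat.), t-BuOOH, 4 Å molecular sieves, CH2Cl2, −20 °C
Reagents that add atoms: tert-butyl hydroperoxide, CC(C)(C)OO
Why: Sharpless asymmetric epoxidation of an allylic alcohol; the D-tartrate catalyst delivers oxygen to the face that gives the 2R,3R epoxy alcohol, and the E geometry fixes the cis relation of the two methyl groups.

Step 16
Reactants: 24 [(2R,3R)-2,3-dimethyloxiran-2-yl]methanol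
Product: 25 (2S,3R)-2,3-dimethyloxirane-2-carboxylic acid
Conditions: TEMPO (cat.), PhI(OAc)2, MeCN/H2O, rt
Reagents that add atoms: water, O
Why: Oxoammonium oxidation of a primary alcohol to the acid through the aldehyde hydrate; neither oxirane carbon is involved, so the configuration is kept (the C2 descriptor changes by priority only).

Step 17
Reactants: 25 (2S,3R)-2,3-dimethyloxirane-2-carboxylic acid; 22 (1R,4Z,6R,7R,8R,10R,11R)-13-(dimethylamino)-8,10-dihydroxy-1-(methanesulfonyloxy)germacr-4-en-12,6-olide
Product: 27 (1R,4Z,6R,7R,8R,10R,11R)-13-(dimethylamino)-8-{[(2S,3R)-2,3-dimethyloxirane-2-carbonyl]oxy}-10-hydroxy-1-(methanesulfonyloxy)germacr-4-en-12,6-olide, via mixed anhydride 26 (not isolated)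
Conditions: 25, 2,4,6-Cl3C6H2COCl, Et3N, THF, rt; then 22, DMAP, toluene, rt
Reagents that add atoms: none
Why: Yamaguchi esterification; the C8 hydroxyl is the only acylable hydroxyl (C10 is tertiary, C1 is sulfonylated), and acylating now keeps the C8 oxygen from attacking C1 or the lactone carbonyl in the next, basic step.

Step 18
Reactants: 27 (1R,4Z,6R,7R,8R,10R,11R)-13-(dimethylamino)-8-{[(2S,3R)-2,3-dimethyloxirane-2-carbonyl]oxy}-10-hydroxy-1-(methanesulfonyloxy)germacr-4-en-12,6-olide
Product: 28 (1S,4Z,6R,7R,8R,10R,11R)-13-(dimethylamino)-8-{[(2S,3R)-2,3-dimethyloxirane-2-carbonyl]oxy}-1,10-epoxygermacr-4-en-12,6-olide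
Conditions: DBU, toluene, 40 °C
Reagents that add atoms: none
Why: Intramolecular Williamson closure (3-exo-tet): the C10 oxygen displaces the anti-periplanar C1 mesylate with inversion, so the trans-1R,10R arrangement becomes the cis-oxirane 1S,10R; a non-nucleophilic amidine base spares the hindered ester and the lactone.

Step 19
Reactants: 28 (1S,4Z,6R,7R,8R,10R,11R)-13-(dimethylamino)-8-{[(2S,3R)-2,3-dimethyloxirane-2-carbonyl]oxy}-1,10-epoxygermacr-4-en-12,6-olide
Product: 30 (1S,4Z,6R,7R,8R,10R)-8-{[(2S,3R)-2,3-dimethyloxirane-2-carbonyl]oxy}-1,10-epoxygermacra-4,11(13)-dien-12,6-olide (CNP0165580.2), via trimethylammonium iodide 29 (not isolated)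
Conditions: MeI, MeCN, rt, dark; evaporate; NaHCO3, H2O/EtOAc, rt
Reagents that add atoms: none
Why: Quaternisation of the tertiary amine followed by E1cB elimination of trimethylamine from the β-ammonio lactone, the standard unmasking of an α-methylene lactone; bicarbonate is mild enough for both oxiranes, the ester and the Z alkene, and the C11 stereocentre disappears.

## Compound list

1 | neryl acetate, (2Z)-3,7-dimethylocta-2,6-dien-1-yl acetate | CC(=O)OC/C=C(/C)CCC=C(C)C | starting material
2 | (2Z)-3-methyl-6-oxohex-2-en-1-yl acetate | CC(=O)OC/C=C(/C)CCC=O | intermediate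
3 | (2Z)-6,6-dimethoxy-3-methylhex-2-en-1-yl acetate | CC(=O)OC/C=C(/C)CCC(OC)OC | intermediate
4 | (2Z)-6,6-dimethoxy-3-methylhex-2-en-1-ol | OC/C=C(/C)CCC(OC)OC | intermediate
5 | (2Z)-6,6-dimethoxy-3-methylhex-2-enal | O=C/C=C(/C)CCC(OC)OC | intermediate
6 | methyl propiolate | COC(=O)C#C | starting material
7 | methyl (4R,5Z)-4-hydroxy-9,9-dimethoxy-6-methylnon-5-en-2-ynoate | COC(=O)C#C[C@H](O)/C=C(/C)CCC(OC)OC | intermediate
8 | methyl (2Z,4S,5Z)-4-hydroxy-9,9-dimethoxy-6-methylnona-2,5-dienoate | COC(=O)/C=C\[C@H](O)/C=C(/C)CCC(OC)OC | intermediate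
9 | (5S)-5-[(1Z)-5,5-dimethoxy-2-methylpent-1-en-1-yl]furan-2(5H)-one | O=C1C=C[C@@H](/C=C(/C)CCC(OC)OC)O1 | intermediate
10 | but-3-yn-2-one | CC(=O)C#C | starting material
11 | propane-1,3-dithiol | SCCCS | starting material
12 | 1-(1,3-dithian-2-yl)propan-2-one | CC(=O)CC1SCCCS1 | intermediate
13 | 2-[(2-methyl-1,3-dioxolan-2-yl)methyl]-1,3-dithiane | CC1(CC2SCCCS2)OCCO1 | intermediate
14 | dimethylmethyleneiminium iodide (Eschenmoser's salt) | C=[N+](C)C.[I-] | starting material
15 | 2-lithio-2-[(2-methyl-1,3-dioxolan-2-yl)methyl]-1,3-dithiane | [Li]C1(CC2(C)OCCO2)SCCCS1 | intermediate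
16 | lithium enolate of the (4S,5R)-4-dithianyl-5-alkenyl lactone | [Li]OC1=C[C@H](C3(CC2(C)OCCO2)SCCCS3)[C@@H](/C=C(/C)CCC(OC)OC)O1 | intermediate
17 | (3R,4S,5R)-3-[(dimethylamino)methyl]-5-[(1Z)-5,5-dimethoxy-2-methylpent-1-en-1-yl]-4-{2-[(2-methyl-1,3-dioxolan-2-yl)methyl]-1,3-dithian-2-yl}oxolan-2-one | CN(C)C[C@@H]1C(=O)O[C@H](/C=C(/C)CCC(OC)OC)[C@H]1C3(CC2(C)OCCO2)SCCCS3 | intermediate
18 | (3R,4S,5R)-3-[(dimethylamino)methyl]-5-[(1Z)-2-methyl-5-oxopent-1-en-1-yl]-4-[2-(2-oxopropyl)-1,3-dithian-2-yl]oxolan-2-one | CN(C)C[C@@H]1C(=O)O[C@H](/C=C(/C)CCC=O)[C@H]1C2(CC(C)=O)SCCCS2 | intermediate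
19 | (1R,4Z,6R,7S,10R,11R)-13-(dimethylamino)-1,10-dihydroxy-8,8-(propane-1,3-diyldisulfanediyl)germacr-4-en-12,6-olide | CN(C)C[C@@H]1C(=O)O[C@@H]2/C=C(/C)CC[C@@H](O)[C@](C)(O)CC3(SCCCS3)[C@@H]12 | intermediate
20 | (1R,4Z,6R,7S,10R,11R)-13-(dimethylamino)-10-hydroxy-1-(methanesulfonyloxy)-8,8-(propane-1,3-diyldisulfanediyl)germacr-4-en-12,6-olide | CN(C)C[C@@H]1C(=O)O[C@@H]2/C=C(/C)CC[C@@H](OS(C)(=O)=O)[C@](C)(O)CC3(SCCCS3)[C@@H]12 | intermediate
21 | (1R,4Z,6R,7S,10R,11R)-13-(dimethylamino)-10-hydroxy-1-(methanesulfonyloxy)-8-oxogermacr-4-en-12,6-olide | CN(C)C[C@@H]1C(=O)O[C@@H]2/C=C(/C)CC[C@@H](OS(C)(=O)=O)[C@](C)(O)CC(=O)[C@@H]12 | intermediate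
22 | (1R,4Z,6R,7R,8R,10R,11R)-13-(dimethylamino)-8,10-dihydroxy-1-(methanesulfonyloxy)germacr-4-en-12,6-olide | CN(C)C[C@@H]1C(=O)O[C@@H]2/C=C(/C)CC[C@@H](OS(C)(=O)=O)[C@](C)(O)C[C@@H](O)[C@@H]12 | intermediate
23 | (2E)-2-methylbut-2-en-1-ol | C/C=C(\C)CO | starting material
24 | [(2R,3R)-2,3-dimethyloxiran-2-yl]methanol | OC[C@@]1(C)O[C@@H]1C | intermediate
25 | (2S,3R)-2,3-dimethyloxirane-2-carboxylic acid | OC(=O)[C@@]1(C)O[C@@H]1C | intermediate
26 | (2S,3R)-2,3-dimethyloxirane-2-carboxylic 2,4,6-trichlorobenzoic anhydride | O=C(OC(=O)[C@@]1(C)O[C@@H]1C)c1c(Cl)cc(Cl)cc1Cl | intermediate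
27 | (1R,4Z,6R,7R,8R,10R,11R)-13-(dimethylamino)-8-{[(2S,3R)-2,3-dimethyloxirane-2-carbonyl]oxy}-10-hydroxy-1-(methanesulfonyloxy)germacr-4-en-12,6-olide | CN(C)C[C@@H]1C(=O)O[C@@H]2/C=C(/C)CC[C@@H](OS(C)(=O)=O)[C@](C)(O)C[C@@H](OC(=O)[C@@]3(C)O[C@@H]3C)[C@@H]12 | intermediate
28 | (1S,4Z,6R,7R,8R,10R,11R)-13-(dimethylamino)-8-{[(2S,3R)-2,3-dimethyloxirane-2-carbonyl]oxy}-1,10-epoxygermacr-4-en-12,6-olide | CN(C)C[C@@H]1C(=O)O[C@@H]2/C=C(/C)CC[C@@H]3O[C@]3(C)C[C@@H](OC(=O)[C@@]3(C)O[C@@H]3C)[C@@H]12 | intermediate
29 | N-methyl quaternary ammonium iodide of 28 (13-trimethylammonio) | C[N+](C)(C)C[C@@H]1C(=O)O[C@@H]2/C=C(/C)CC[C@@H]3O[C@]3(C)C[C@@H](OC(=O)[C@@]3(C)O[C@@H]3C)[C@@H]12.[I-] | intermediate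
30 | (1S,4Z,6R,7R,8R,10R)-8-{[(2S,3R)-2,3-dimethyloxirane-2-carbonyl]oxy}-1,10-epoxygermacra-4,11(13)-dien-12,6-olide (CNP0165580.2) | C=C1C(=O)O[C@@H]2/C=C(/C)CC[C@@H]3O[C@]3(C)C[C@@H](OC(=O)[C@@]3(C)O[C@@H]3C)[C@@H]12 | target

## Step count and risks

Total: 19 steps. Longest linear sequence: 15 steps (steps 1–6, 9–14, 17–19); steps 7–8 and 15–16 are side branches.

**Step 9 (key step).**
- What may go wrong: proton transfer from the C6–H of 9, which is allylic to C4=C5 as well as γ to the lactone carbonyl, to the hindered carbanion 15, or 1,2-attack on the lactone carbonyl. Either returns no adduct, and the first erodes the C6 configuration.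
- Fallback (sets out from 13, returns at 17): make the same two bonds on a butenolide without the extra allylic activation, and attach the alkenyl chain afterwards.
 - Lithiated 13 is added to (5S)-5-({[tert-butyl(dimethyl)silyl]oxy}methyl)furan-2(5H)-one F1 (from commercial (S)-5-(hydroxymethyl)furan-2(5H)-one, TBSCl and imidazole), and the enolate is trapped with 14 to give the silyloxymethyl lactone F2.
 - Et3N·3HF frees the primary alcohol F3, and SO3·pyridine/DMSO/i-Pr2NEt gives the aldehyde F4.
 - A salt-free Wittig reaction with the ylide from (5,5-dimethoxypentan-2-yl)triphenylphosphonium bromide F5 (from ethyltriphenylphosphonium bromide, n-BuLi and 3-bromo-1,1-dimethoxypropane) forms C4=C5 and gives 17.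
 - This variant is longer and its Wittig step would need separation of the E isomer, so it is held in reserve.

**Step 11 (pinacol ring closure).**
- What may go wrong: erosion of the dithiane by the thiophilic low-valent titanium, oligomerisation in place of ten-membered closure, and above all poor facial selectivity at C10, or a cis- rather than trans-diol.
- Fallback (sets out from 17, returns at 21): remove sulfur before the closure and carry C8 as a silyl ether. The C8 configuration is immaterial here because C8 is returned to the ketone.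
 - Hg(ClO4)2/CaCO3 in THF/H2O at 0 °C unmasks the C8 ketone F6 with the O,O-acetals intact; NaBH4/CeCl3·7H2O gives the C8 carbinol F7; TBSOTf/2,6-lutidine gives the silyl ether F8.
 - AcOH/H2O/THF gives the keto aldehyde F9, and the same TiCl3(DME)1.5/Zn–Cu closure gives the diol F10.
 - MsCl/Et3N gives the C1 mesylate F11; HF·pyridine gives the C8 alcohol F12; Dess–Martin periodinane returns the route to 21, where step 14 sets C8.
 - Without sulfur present, unwanted diol isomers of F10 can be cleaved with NaIO4 back to F9 and recycled.

**Step 14 (directed reduction).**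
- What may go wrong: slow ligand exchange of the tertiary C10 hydroxyl, or a ring conformation that keeps it away from the carbonyl, would let external hydride attack compete and lower the selectivity at C8.
- Fallback (sets out from 21, returns at 27): if reduction of 21 gives mainly the 8S carbinol F13 (for example with NaBH4/CeCl3·7H2O), Mitsunobu esterification of F13 with acid 25 (PPh3, DIAD, toluene) inverts C8 and installs the acyl group in one operation, giving 27.

**Step 5 (asymmetric alkynylation).**
- What may go wrong: Z-to-E isomerisation of enal 5 during the long exposure to Lewis-acidic zinc species, and incomplete enantioselectivity with a Z-β,β-disubstituted enal.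
- Fallback (sets out from 5, returns at 7): separate C–C bond formation from stereocontrol.
 - Lithiated 6 (n-BuLi, THF, −78 °C) adds rapidly to 5 to give the racemic carbinol F14, and MnO2 oxidises it to the ynone F15.
 - Reduction with B-isopinocampheyl-9-borabicyclo[3.3.1]nonane (Alpine-Borane) made from (+)-α-pinene, which reduces alkynyl ketones with the alkyne as the small group, should give the 4R carbinol 7.

## Further compounds

F1 | step 9 | (5S)-5-({[tert-butyl(dimethyl)silyl]oxy}methyl)furan-2(5H)-one | O=C1C=C[C@@H](CO[Si](C)(C)C(C)(C)C)O1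
F2 | step 9 | (3R,4S,5S)-5-({[tert-butyl(dimethyl)silyl]oxy}methyl)-3-[(dimethylamino)methyl]-4-{2-[(2-methyl-1,3-dioxolan-2-yl)methyl]-1,3-dithian-2-yl}oxolan-2-one | CN(C)C[C@@H]1C(=O)O[C@H](CO[Si](C)(C)C(C)(C)C)[C@H]1C3(CC2(C)OCCO2)SCCCS3
F3 | step 9 | (3R,4S,5S)-3-[(dimethylamino)methyl]-5-(hydroxymethyl)-4-{2-[(2-methyl-1,3-dioxolan-2-yl)methyl]-1,3-dithian-2-yl}oxolan-2-one | CN(C)C[C@@H]1C(=O)O[C@H](CO)[C@H]1C3(CC2(C)OCCO2)SCCCS3
F4 | step 9 | (2S,3S,4R)-4-[(dimethylamino)methyl]-3-{2-[(2-methyl-1,3-dioxolan-2-yl)methyl]-1,3-dithian-2-yl}-5-oxooxolane-2-carbaldehyde | CN(C)C[C@@H]1C(=O)O[C@H](C=O)[C@H]1C3(CC2(C)OCCO2)SCCCS3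
F5 | step 9 | (5,5-dimethoxypentan-2-yl)triphenylphosphonium bromide | COC(OC)CCC(C)[P+](c1ccccc1)(c1ccccc1)c1ccccc1.[Br-]
F6 | step 11 | (3R,4S,5R)-5-[(1Z)-5,5-dimethoxy-2-methylpent-1-en-1-yl]-3-[(dimethylamino)methyl]-4-[(2-methyl-1,3-dioxolan-2-yl)acetyl]oxolan-2-one | CN(C)C[C@@H]1C(=O)O[C@H](/C=C(/C)CCC(OC)OC)[C@H]1C(=O)CC2(C)OCCO2
F7 | step 11 | C8 carbinol from F6 (either C8 epimer), 4-[1-hydroxy-2-(2-methyl-1,3-dioxolan-2-yl)ethyl] lactone | CN(C)C[C@@H]1C(=O)O[C@H](/C=C(/C)CCC(OC)OC)[C@H]1C(O)CC2(C)OCCO2
F8 | step 11 | tert-butyldimethylsilyl ether of F7 | CN(C)C[C@@H]1C(=O)O[C@H](/C=C(/C)CCC(OC)OC)[C@H]1C(O[Si](C)(C)C(C)(C)C)CC2(C)OCCO2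
F9 | step 11 | keto aldehyde from F8 (C1 aldehyde, C10 methyl ketone, C8 silyl ether) | CN(C)C[C@@H]1C(=O)O[C@H](/C=C(/C)CCC=O)[C@H]1C(O[Si](C)(C)C(C)(C)C)CC(C)=O
F10 | step 11 | (1R,4Z,6R,10R)-13-(dimethylamino)-1,10-dihydroxy-8-[tert-butyl(dimethyl)silyl]oxygermacr-4-en-12,6-olide (either C8 epimer) | CN(C)C[C@@H]1C(=O)O[C@@H]2/C=C(/C)CC[C@@H](O)[C@](C)(O)CC(O[Si](C)(C)C(C)(C)C)[C@@H]12
F11 | step 11 | C1 methanesulfonate of F10 | CN(C)C[C@@H]1C(=O)O[C@@H]2/C=C(/C)CC[C@@H](OS(C)(=O)=O)[C@](C)(O)CC(O[Si](C)(C)C(C)(C)C)[C@@H]12
F12 | step 11 | C8 alcohol from F11 (either C8 epimer) | CN(C)C[C@@H]1C(=O)O[C@@H]2/C=C(/C)CC[C@@H](OS(C)(=O)=O)[C@](C)(O)CC(O)[C@@H]12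
F13 | step 14 | (1R,4Z,6R,7R,8S,10R,11R)-13-(dimethylamino)-8,10-dihydroxy-1-(methanesulfonyloxy)germacr-4-en-12,6-olide (8-epimer of 22) | CN(C)C[C@@H]1C(=O)O[C@@H]2/C=C(/C)CC[C@@H](OS(C)(=O)=O)[C@](C)(O)C[C@H](O)[C@@H]12
F14 | step 5 | racemic methyl (5Z)-4-hydroxy-9,9-dimethoxy-6-methylnon-5-en-2-ynoate | COC(=O)C#CC(O)/C=C(/C)CCC(OC)OC
F15 | step 5 | methyl (5Z)-9,9-dimethoxy-6-methyl-4-oxonon-5-en-2-ynoate | COC(=O)C#CC(=O)/C=C(/C)CCC(OC)OC
A1 | alternative 1 | thirteen-membered diallylic ether (O between C6 and C13; Z C4=C5, Z C1=C10, C7=C11; O8 PMB; O12 TBS) | O1C/C=C(/C)CC/C=C(/C)C[C@@H](OCc2ccc(OC)cc2)C=C(CO[Si](C)(C)C(C)(C)C)C1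
A2 | alternative 1 | ten-membered Z,Z-dien-6-ol with 3-silyloxyprop-1-en-2-yl on C7 (O8 PMB) | O[C@@H]1/C=C(/C)CC/C=C(/C)C[C@@H](OCc2ccc(OC)cc2)[C@H]1C(=C)CO[Si](C)(C)C(C)(C)C
A3 | alternative 2 | open-chain trans lactone with C4 alkenyl iodide and C2=C3 vinyl oxirane (O8 TBS) | C=C[C@@H]1O[C@]1(C)C[C@@H](O[Si](C)(C)C(C)(C)C)[C@H]1CC(=O)O[C@@H]1/C=C(/C)I
A4 | alternative 2 | epoxy trans lactone lacking C13 (O8 TBS) | C1C(=O)O[C@@H]2/C=C(/C)CC[C@@H]3O[C@]3(C)C[C@@H](O[Si](C)(C)C(C)(C)C)[C@@H]12
A5 | alternative 3 | open-chain trans lactone with C8 bromomethyl ketone and C10 methyl ketone (O1 PMB) | CC(=O)[C@H](OCc1ccc(OC)cc1)CC/C(C)=C\[C@H]1OC(=O)C[C@@H]1C(=O)CBr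
A6 | alternative 3 | ten-membered 10-hydroxy-8-ketone trans lactone (O1 PMB) | C1C(=O)O[C@@H]2/C=C(/C)CC[C@@H](OCc3ccc(OC)cc3)[C@](C)(O)CC(=O)[C@@H]12
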